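I started from amounts: in the teal run the left-handed product stopped near 8.80 % of the combined charge, while left-handed substrate still stood at 40.9 %.

| flask | left-handed substrate | right-handed substrate | partner | free catalyst | remark |
|---|---|---|---|---|---|
| ochre | 0.10 M | 0.10 M | 0.20 M | 0.50 mM | run made earlier |
| teal | 0.10 M | 0.10 M | 0.20 M | 0.75 mM | run made earlier |
| amber | 0.10 M | 0.10 M | 0.10 M | 1 mM | run made earlier |
| flask | 0.10 M | 0.10 M | 0.200 M | 1.0 mM |  |

| run | time / min | left-handed product / % | left-handed substrate / % |
|---|---|---|---|
| ochre | 3.00 | 4.2 | 46.3 |
| ochre | 6.00 | 5.3 | 45.0 |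
| ochre | 10.0 | 6.7 | 43.6 |
| ochre | 12.0 | 5.6 | 43.2 |
| ochre | 15.0 | 5.8 | 44.6 |
| ochre | 20.0 | 5.5 | 43.5 |
| teal | 3.00 | 6.3 | 45.1 |
| teal | 6.00 | 7.4 | 42.6 |
| teal | 10.0 | 8.6 | 41.4 |
| teal | 12.0 | 8.4 | 41.6 |
| teal | 15.0 | 9.3 | 40.5 |
| teal | 20.0 | 8.7 | 40.9 |
| amber | 1.33 | 2.0 | 48.0 |
| amber | 2.50 | 3.7 | 47.4 |
| amber | 5.00 | 3.8 | 44.7 |
| amber | 10.0 | 5.8 | 44.7 |
| amber | 20.0 | 6.1 | 44.2 |

(readings scatter by 0.5 percentage points)

1. apparent order in partner when 5.0 % of the left-handed substrate and right-handed substrate together are converted (percent change of the rate of making left-handed product for one percent more partner charged)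

- free catalyst is single-handed; left-handed substrate and right-handed substrate are mirror images of each other, charged as a racemate, each of them at the stated concentration
- the numbers in the tables scatter with a standard deviation of 0.5 percentage points
- on the list of suspects stand: partner <-> dormant form; free catalyst -> spent catalyst; partner + free catalyst + left-handed substrate -> free catalyst + left-handed product; partner + free catalyst + right-handed substrate -> free catalyst + right-handed product

I read this as catalyst lost on its own clock, with the partner setting how much each catalyst made first. Scaled to the flask, teal gave a plateau of 11.7 %, and amber, scaled for catalyst and partner, gave 11.9 %. On that picture the rate follows the room left under the plateau, and more partner lifts the plateau in proportion. I counted the whole 5.0 % as left-handed product, a ceiling, since the right-handed product was unread. That gave 0.426 as the plateau fraction, the share of the plateau already made at the look. The order is then one over one minus that fraction, 1.74 by my reckoning.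

The forecast differed and stood at 1.4: “Assuming moderate selectivity”, it took 3.5 % of the charge as left-handed product.

The flask gave 1.6.

    partner ⇌ dormant form (K = 1.10, k = 2.57 × 10⁻⁴ s⁻¹)
    free catalyst → spent catalyst (k = 0.00451 s⁻¹)
    partner + free catalyst + left-handed substrate → free catalyst + left-handed product (k = 6.75 M⁻² s⁻¹)
    partner + free catalyst + right-handed substrate → free catalyst + right-handed product (k = 0.262 M⁻² s⁻¹)

In the flask, left-handed product stood at 4.59 % beside 0.187 % of right-handed product after 1.50 min, and it stood at 11.6 % after 150 min; applying that early split to the 5.0 % gave a fraction of 0.413. For the flask with twice the catalyst, two minus my earlier 0.426 over one minus 0.426 gave a rate factor of 2.74, and that run stood at 2.58. The largest single effect on the order came from the loss of free catalyst to spent catalyst: the same flask without that loss gave an order of 1.1.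

The earlier runs and the new flask were generated by integration on assumed constants; scatter was added.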